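**Plan**
1. Retrosynthesis: ring B, the central ring of the triquinane (ring A = pyran-fused cyclopentenone, ring C = ring carrying CH3/CO2H), is cut last at its two unshared bonds, C(quaternary, CH3)–CH(ring C) and CH(α' to C=O)–CH2, giving silyl dienol ether 23 and enal 27.
2. Enabling feature: in ring A the CH3-bearing carbon is γ and its neighbour α' to the 2-alkoxycyclopentenone C=O (a 1,2-dinucleophile); the other three ring B carbons are Cβ, Cα and CHO of a cyclopent-1-ene-1-carbaldehyde built on ring C (a 1,3-dielectrophile).
3. Earlier cuts: dihydropyran by hetero-Diels–Alder reaction (methylene dione 20 + Z-cyclononenone 14); nine-membered ring at its trisubstituted olefin (metathesis of 13); cyclobutane by enamine/acrylate [2+2].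
4. Forward order of rings: cyclobutane (steps 1–5), nine-membered ring (6), dihydropyran with ring A attached (8), ring C separately (11–13), ring B last (14); then conjugate reduction and ester hydrolysis.
5. Stereochemistry: cyclobutane CH carbons by Rh-catalysed conjugate addition and trans equilibration; pyran C–O and CH by suprafacial addition to the Z olefin; ring C quaternary carbon by Cu-catalysed conjugate methylation.
6. The ring A/B quaternary carbon and both CH of the ring B/C fusion arise in the key step (amine catalyst, anti approach, forced cis fusion); the CH next to the ketone by protonation to the cis-fused ring.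

Key step: step 14

Remark on the chemistry: the two cyclobutane CH carbons of the target are antipodal to those of commercial (−)-β-caryophyllene and (−)-isocaryophyllene, and H and CH3 are cis on the pyran ring (adduct of a Z olefin), so the terpene half is built (steps 1–6) rather than bought. Dione 18 is drawn as the diketone although it is largely enolised. The chiral ligands and the amine catalyst are named as the antipodes expected to give the stated centres; the facial sense of each is an assumption of the proposal.

Step 1
Reactants: 1 4-(2-methylprop-1-en-1-yl)morpholine; 2 methyl acrylate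
Product: 3 methyl 3,3-dimethyl-2-(morpholin-4-yl)cyclobutane-1-carboxylate
Conditions: MeCN, reflux
Reagents that add atoms: none
Why: Thermal enamine–acrylate [2+2] cycloaddition (Michael addition of the enamine β-carbon, then closure of the ester enolate onto the iminium carbon) should give the aminocyclobutane with the gem-dimethyl carbon bonded to the acrylate CH2; both stereocentres are removed in step 2.

Step 2
Reactants: 3 methyl 3,3-dimethyl-2-(morpholin-4-yl)cyclobutane-1-carboxylate
Product: 5 methyl 3,3-dimethylcyclobut-1-ene-1-carboxylate, via ammonium iodide 4 (not isolated)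
Conditions: MeI, MeCN, 40 °C; then K2CO3, 60 °C
Reagents that add atoms: none
Why: N-Methylation followed by Hofmann-type E1cB elimination of the β-ammonio ester should give the conjugated cyclobutene, the hydrogen α to the ester being the only β-hydrogen.

Step 3
Reactants: 5 methyl 3,3-dimethylcyclobut-1-ene-1-carboxylate; 6 4,4,5,5-tetramethyl-2-vinyl-1,3,2-dioxaborolane
Product: 7 methyl (1R,2S)-3,3-dimethyl-2-vinylcyclobutane-1-carboxylate
Conditions: [RhCl(cod)]2 (2.5 mol%), (S)-BINAP (6 mol%), KOH (10 mol%), 1,4-dioxane/H2O 10:1, 60 °C; then NaOMe (0.2 equiv), MeOH, rt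
Reagents that add atoms: none
Why: Hayashi–Miyaura conjugate addition of the alkenylboronate to the strained cyclobutene ester should set the CH next to the gem-dimethyl carbon under ligand control (the BINAP antipode is the one taken to give 2S; its mirror image would give ent-7), and methoxide equilibration should place the ester trans to the vinyl group.

Step 4
Reactants: 7 methyl (1R,2S)-3,3-dimethyl-2-vinylcyclobutane-1-carboxylate; 8 2-bromopropene
Product: 10 methyl (1R,2S)-3,3-dimethyl-2-(3-methylbut-3-en-1-yl)cyclobutane-1-carboxylate, via alkylborane 9 (not isolated)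
Conditions: 9-BBN (1.2 equiv), THF, 0 °C to rt; then 2-bromopropene, PdCl2(dppf) (5 mol%), aq. K3PO4, DMF, 50 °C
Reagents that add atoms: none
Why: Anti-Markovnikov hydroboration of the vinyl group and B-alkyl Suzuki–Miyaura coupling of the primary alkylborane with the alkenyl bromide should extend the side chain without touching the ring stereocentres.

Step 5
Reactants: 10 methyl (1R,2S)-3,3-dimethyl-2-(3-methylbut-3-en-1-yl)cyclobutane-1-carboxylate; 11 but-3-en-1-ylmagnesium bromide
Product: 13 1-[(1R,2S)-3,3-dimethyl-2-(3-methylbut-3-en-1-yl)cyclobutyl]pent-4-en-1-one, via Weinreb amide 12 (not isolated)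
Conditions: MeNH(OMe)·HCl (1.5 equiv), iPrMgCl (3 equiv), THF, −20 °C; then 11 (2 equiv), 0 °C to rt; aq. NH4Cl
Reagents that add atoms: none
Why: The chloromagnesium amide converts the ester into the Weinreb amide in the flask, and the Grignard reagent should stop at the ketone through the chelated tetrahedral intermediate; the α-centre stays in the more stable trans arrangement.

Step 6
Reactants: 13 1-[(1R,2S)-3,3-dimethyl-2-(3-methylbut-3-en-1-yl)cyclobutyl]pent-4-en-1-one
Product: 14 (1S,4Z,9R)-4,11,11-trimethylbicyclo[7.2.0]undec-4-en-8-one
Conditions: second-generation Grubbs catalyst (10 mol%), toluene (0.001 M), 80 °C, argon sparge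
Reagents that add atoms: none
Why: Ring-closing olefin metathesis at high dilution should join the 1,1-disubstituted and the monosubstituted olefin; the trans-fused cyclobutane pre-organises the two arms and the Z olefin is the thermodynamic isomer in a nine-membered ring.

Step 7
Reactants: 15 dimethyl 3-methylpentanedioate; 16 dimethyl oxalate
Product: 18 4-methylcyclopentane-1,2-dione, via diester dione 17 (not isolated)
Conditions: NaOMe (2.2 equiv), MeOH, reflux; then 20% aq. H2SO4, reflux
Reagents that add atoms: none
Why: Double Claisen (Dieckmann-type) condensation of the glutarate with the oxalate should give the cyclopentane-1,2-dione diester, and acidic hydrolysis with loss of CO2 from both β-keto acids should leave the symmetric dione.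

Step 8
Reactants: 18 4-methylcyclopentane-1,2-dione; 14 (1S,4Z,9R)-4,11,11-trimethylbicyclo[7.2.0]undec-4-en-8-one
Product: 21 pyran-fused keto enone, via Mannich base hydroiodide 19 (not isolated), via methylene dione 20 (not isolated)
Conditions: 18 (2 equiv), Eschenmoser's salt (2 equiv), CH2Cl2, rt; solvent change to toluene, 14 (1 equiv), 100 °C, sealed tube
Reagents that add atoms: N,N-dimethylmethyleneiminium iodide (Eschenmoser's salt), C=[N+](C)C.[I-]
Why: Mannich reaction at the enol carbon and thermal loss of dimethylamine should give the α-methylene-1,2-dione, an electron-poor 1-oxadiene that adds to the Z olefin in an inverse-demand hetero-Diels–Alder reaction with O at the more substituted carbon; suprafacial addition gives the cis ring fusion, approach is expected on the olefin face remote from the gem-dimethyl carbon, the ketone is kept so that no exocyclic olefin competes, and the two epimers at the ring A CH–CH3 converge in step 10.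

Step 9
Reactants: 21 pyran-fused keto enone
Product: 22 pyran-fused enone with exocyclic methylene
Conditions: KN(SiMe3)2 (1.05 equiv), THF, −78 to 0 °C; then Ph3P=CH2 (3 equiv, from Ph3PCH3Br and KN(SiMe3)2), 0 °C to rt; aq. NH4Cl
Reagents that add atoms: methyltriphenylphosphonium bromide, C[P+](c1ccccc1)(c1ccccc1)c1ccccc1.[Br-]
Why: Wittig methylenation should take place only at the saturated nine-membered ketone because the more acidic cyclopentenone is held as its potassium dienolate until work-up.

Step 10
Reactants: 22 pyran-fused enone with exocyclic methylene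
Product: 23 tert-butyldimethylsilyl dienol ether of ring A
Conditions: TBSOTf (1.3 equiv), Et3N (2 equiv), CH2Cl2, 0 °C; then 40 °C, 1 h
Reagents that add atoms: tert-butyldimethylsilyl trifluoromethanesulfonate, CC(C)(C)[Si](C)(C)OS(=O)(=O)C(F)(F)F
Why: Soft enolisation silylates the enone oxygen, and suprafacial 1,5-hydrogen shifts of the resulting cyclopentadiene should funnel both epimers into the fully substituted 1-silyloxy-1,3-diene, in which the CH3-bearing carbon is the γ-terminus.

Step 11
Reactants: 24 methyl 3-oxocyclopent-1-ene-1-carboxylate
Product: 25 methyl (R)-1-methyl-3-oxocyclopentane-1-carboxylate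
Conditions: Me2Zn (1.5 equiv), Cu(OTf)2 (2 mol%), (S,R,R)-binaphthol phosphoramidite of bis(1-phenylethyl)amine (4 mol%), toluene, −30 °C; aq. NH4Cl
Reagents that add atoms: dimethylzinc, C[Zn]C
Why: Copper-catalysed asymmetric conjugate addition of the methylzinc reagent to the carbon β to the ketone should create the quaternary carbon under ligand control (the ligand antipode is the one taken to give R).

Step 12
Reactants: 25 methyl (R)-1-methyl-3-oxocyclopentane-1-carboxylate
Product: 26 methyl (R)-1-methyl-3-{[(trifluoromethyl)sulfonyl]oxy}cyclopent-3-ene-1-carboxylate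
Conditions: LiN(SiMe3)2 (1.1 equiv), THF, −78 °C; PhNTf2 (1.2 equiv), −78 to 0 °C
Reagents that add atoms: N-phenylbis(trifluoromethanesulfonimide), O=S(=O)(N(c1ccccc1)S(=O)(=O)C(F)(F)F)C(F)(F)F
Why: Kinetic deprotonation by the bulky amide should occur at the α-CH2 remote from the quaternary carbon, and O-sulfonylation of the enolate fixes the double bond on that side.

Step 13
Reactants: 26 methyl (R)-1-methyl-3-{[(trifluoromethyl)sulfonyl]oxy}cyclopent-3-ene-1-carboxylate
Product: 27 methyl (R)-3-formyl-1-methylcyclopent-3-ene-1-carboxylate
Conditions: CO (1 atm), Pd(OAc)2 (5 mol%), dppp (5 mol%), Et3SiH (2 equiv), Et3N (2.5 equiv), DMF, 70 °C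
Reagents that add atoms: carbon monoxide, [C-]#[O+]
Why: Palladium-catalysed reductive carbonylation (oxidative addition, CO insertion, hydride transfer from the silane) should convert the enol triflate into the conjugated aldehyde without moving the double bond.

Step 14
Reactants: 23 tert-butyldimethylsilyl dienol ether of ring A; 27 methyl (R)-3-formyl-1-methylcyclopent-3-ene-1-carboxylate
Product: 29 cross-conjugated dienone ester, via keto aldehyde 28 (not isolated)
Conditions: 23 (1 equiv), 27 (1.5 equiv), 9-amino-9-deoxy-epi-quinine (20 mol%), CF3CO2H (40 mol%), CH2Cl2/H2O 10:1, −20 °C; then 40 °C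
Reagents that add atoms: none
Why: Proposed new method: the primary ammonium salt turns enal 27 into its iminium ion, the γ-carbon of dienol ether 23 (the carbon carrying the ring A methyl group) adds to the β-carbon, water takes the silyl group and returns the ring A enone to give 28, and the same salt then condenses the formyl group (as iminium ion) with the enol of the ring A ketone and eliminates the amine to give 29. The closest known reactions are the amine-catalysed vinylogous Mukaiyama–Michael addition of 5-alkyl-2-silyloxyfurans to enals, which also makes a quaternary γ-carbon, and the amine-catalysed aldol condensation of 1,6-dicarbonyl compounds to 1-acylcyclopentenes; new are the carbocyclic dienol ether, the α-branched cyclic enal and the coupling of both events. Ring B is the only ring closed, in a 5-(enolexo)-exo-trig mode, by bonding the α'-carbon of the ketone to the formyl carbon after the intermolecular bond has joined ring A to ring C. The ring C CH that receives ring A is set by the catalyst, which must leave open the iminium face trans to the ester of (R)-27 (the quinine-derived amine is proposed; the quinidine-derived pseudo-enantiomer gives the other face); the quaternary carbon is set in an open transition state with the pyran flank of 23 turned away from ring C, which leads to the anti disposition of rings A and C; the second ring C CH is epimerisable next to the formyl group and ends cis because only a cis-fused bicyclo[3.3.0]octene can close. The step needs γ- rather than α-attack and conjugate addition rather than Diels–Alder addition of the cyclopentadiene: the α-carbon and both diene termini are fully substituted, and only γ-attack restores the conjugated enone. It also needs the condensation to run through the ketone α'-CH2: the other aldol mode (aldehyde α-carbon onto the hindered ketone) gives an adduct that cannot lose water and reverts.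

Step 15
Reactants: 29 cross-conjugated dienone ester
Product: 30 methyl ester of the target
Conditions: [(Ph3P)CuH]6 (0.4 equiv), toluene, H2O (5 equiv), rt; aq. NH4Cl
Reagents that add atoms: none
Why: Conjugate reduction by the copper hydride should attack only the β-CH of the exocyclic enone (the other enone is tetrasubstituted at its β-carbon and isolated olefins are inert), and protonation of the enolate can only give the cis ring A/B fusion.

Step 16
Reactants: 30 methyl ester of the target
Product: 31 target acid
Conditions: LiOH·H2O (10 equiv), THF/MeOH/H2O 3:1:1, 60 °C; then 1 M HCl to pH 3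
Reagents that add atoms: lithium hydroxide, [Li+].[OH-]
Why: Saponification of the hindered methyl ester should free the acid; the CH next to the ketone already sits in its only stable, cis-fused arrangement and no other base-labile centre is present.

**Compound list**
1 | 4-(2-methylprop-1-en-1-yl)morpholine | CC(C)=CN1CCOCC1 | starting material
2 | methyl acrylate | C=CC(=O)OC | starting material
3 | methyl 3,3-dimethyl-2-(morpholin-4-yl)cyclobutane-1-carboxylate (racemic mixture of isomers) | COC(=O)C1CC(C)(C)C1N1CCOCC1 | intermediate
4 | 4-[2-(methoxycarbonyl)-4,4-dimethylcyclobutyl]-4-methylmorpholin-4-ium iodide | COC(=O)C1CC(C)(C)C1[N+]1(C)CCOCC1.[I-] | intermediate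
5 | methyl 3,3-dimethylcyclobut-1-ene-1-carboxylate | COC(=O)C1=CC(C)(C)C1 | intermediate
6 | 4,4,5,5-tetramethyl-2-vinyl-1,3,2-dioxaborolane | C=CB1OC(C)(C)C(C)(C)O1 | starting material
7 | methyl (1R,2S)-3,3-dimethyl-2-vinylcyclobutane-1-carboxylate (trans) | COC(=O)[C@@H]1CC(C)(C)[C@H]1C=C | intermediate
8 | 2-bromopropene | CC(Br)=C | starting material
9 | methyl (1R,2S)-2-[2-(9-borabicyclo[3.3.1]nonan-9-yl)ethyl]-3,3-dimethylcyclobutane-1-carboxylate | COC(=O)[C@@H]1CC(C)(C)[C@H]1CCB1C2CCCC1CCC2 | intermediate
10 | methyl (1R,2S)-3,3-dimethyl-2-(3-methylbut-3-en-1-yl)cyclobutane-1-carboxylate | COC(=O)[C@@H]1CC(C)(C)[C@H]1CCC(C)=C | intermediate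
11 | but-3-en-1-ylmagnesium bromide (THF solution) | C=CCC[Mg]Br | starting material
12 | (1R,2S)-N-methoxy-N,3,3-trimethyl-2-(3-methylbut-3-en-1-yl)cyclobutane-1-carboxamide | CON(C)C(=O)[C@@H]1CC(C)(C)[C@H]1CCC(C)=C | intermediate
13 | 1-[(1R,2S)-3,3-dimethyl-2-(3-methylbut-3-en-1-yl)cyclobutyl]pent-4-en-1-one | C=CCCC(=O)[C@@H]1CC(C)(C)[C@H]1CCC(C)=C | intermediate
14 | (1S,4Z,9R)-4,11,11-trimethylbicyclo[7.2.0]undec-4-en-8-one | O=C1CC/C=C(C)\CC[C@H]2[C@H]1CC2(C)C | intermediate
15 | dimethyl 3-methylpentanedioate | COC(=O)CC(C)CC(=O)OC | starting material
16 | dimethyl oxalate | COC(=O)C(=O)OC | starting material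
17 | dimethyl 2-methyl-4,5-dioxocyclopentane-1,3-dicarboxylate | COC(=O)C1C(C)C(C(=O)OC)C(=O)C1=O | intermediate
18 | 4-methylcyclopentane-1,2-dione (largely the enol 2-hydroxy-4-methylcyclopent-2-en-1-one) | CC1CC(=O)C(=O)C1 | intermediate
19 | [(2-hydroxy-5-methyl-3-oxocyclopent-1-en-1-yl)methyl]dimethylammonium iodide | CC1CC(=O)C(O)=C1C[NH+](C)C.[I-] | intermediate
20 | 4-methyl-3-methylidenecyclopentane-1,2-dione | C=C1C(C)CC(=O)C1=O | intermediate
21 | pyran-fused keto enone: 14 with a dihydropyran cis-fused across C4–C5 (O on C4, CH2 on C5, both on the olefin face remote from C11; CH3 on C4 cis to H on C5); the pyran enol ether C=C is C2=C3 of a 4-methylcyclopent-2-en-1-one (ring A, both epimers at its CH–CH3); C8 ketone kept | O=C1CC[C@H]2CC3=C(O[C@@]2(C)CC[C@H]2[C@H]1CC2(C)C)C(=O)CC3C | intermediate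
22 | as 21 with the C8 ketone replaced by C=CH2 | C=C1CC[C@H]2CC3=C(O[C@@]2(C)CC[C@H]2[C@H]1CC2(C)C)C(=O)CC3C | intermediate
23 | silyl dienol ether of 22: ring A as 1-(tert-butyldimethylsilyloxy)cyclopenta-1,3-diene with C=C between the former carbonyl carbon and the O-bearing carbon and between the pyran-CH2-bearing carbon and the CH3-bearing carbon | C=C1CC[C@H]2CC3=C(C)CC(O[Si](C)(C)C(C)(C)C)=C3O[C@@]2(C)CC[C@H]2[C@H]1CC2(C)C | intermediate
24 | methyl 3-oxocyclopent-1-ene-1-carboxylate | COC(=O)C1=CC(=O)CC1 | starting material
25 | methyl (R)-1-methyl-3-oxocyclopentane-1-carboxylate | O=C1CC[C@@](C)(C(=O)OC)C1 | intermediate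
26 | methyl (R)-1-methyl-3-{[(trifluoromethyl)sulfonyl]oxy}cyclopent-3-ene-1-carboxylate | O=S(=O)(OC1=CC[C@@](C)(C(=O)OC)C1)C(F)(F)F | intermediate
27 | methyl (R)-3-formyl-1-methylcyclopent-3-ene-1-carboxylate | O=CC1=CC[C@@](C)(C(=O)OC)C1 | intermediate
28 | keto aldehyde: 22 whose ring A CH3-bearing carbon is quaternary and bonded to C4 of methyl 3-formyl-1-methylcyclopentane-1-carboxylate (ring C), trans to the ester on ring C; formyl-bearing carbon epimerisable | C=C1CC[C@H]2CC3=C(O[C@@]2(C)CC[C@H]2[C@H]1CC2(C)C)C(=O)C[C@]3(C)[C@@H]1C[C@@](C)(C(=O)OC)CC1C=O | intermediate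
29 | dienone ester: methyl ester of 31 with a C=C in ring B between the ring A/B fusion carbon next to the ketone and the ring B CH | C=C1CC[C@H]2CC3=C(O[C@@]2(C)CC[C@H]2[C@H]1CC2(C)C)C(=O)C1=C[C@H]2C[C@](C)(C(=O)OC)C[C@H]2[C@]31C | intermediate
30 | methyl ester of the target | C=C1CC[C@H]2CC3=C(O[C@@]2(C)CC[C@H]2[C@H]1CC2(C)C)C(=O)[C@@H]1C[C@H]2C[C@](C)(C(=O)OC)C[C@H]2[C@]31C | intermediate
31 | CNP0483070.2 | C=C1CC[C@H]2CC3=C(O[C@@]2(C)CC[C@H]2[C@H]1CC2(C)C)C(=O)[C@@H]1C[C@H]2C[C@](C)(C(=O)O)C[C@H]2[C@]31C | target

**Step count and risks**
Total steps: 16. Longest linear sequence: 12 (steps 1–6, 8–10, 14–16).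

Step 14 (proposed new method). What may go wrong: slow iminium formation from the α-branched enal, attack through the α-carbon or cycloaddition across the diene, and poor facial selectivity in the bond-forming event. Fallback by known chemistry, in two operations: it sets out from enone 22 and enal 27. Both carbonyl compounds are complexed with Al(OC6H3-2,6-Ph2)3 and 22 is deprotonated at the γ-position with LiN(iPr)2. The bulky aluminium phenoxide shields the α-carbon and the formyl carbon, so the dienolate γ-carbon should add 1,4 to the enal and give keto aldehyde 28. This is isolated, freed from diastereomers and closed with pyrrolidinium acetate (aldol condensation), and the route is rejoined at 29. No compound outside the list is made (F0).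

Step 6. What may go wrong: oligomerisation by acyclic diene metathesis and failure to engage the 1,1-disubstituted olefin in a nine-membered ring closure. Fallback: it sets out from dienone 13. The ketone is protected as the dioxolane F1 (ethylene glycol, pyridinium tosylate). Both terminal olefins are cleaved by ozonolysis (O3, then Me2S) to the keto aldehyde F2. The ring is closed by intramolecular McMurry coupling of the methyl ketone with the aldehyde, a union of two carbonyl carbons of like polarity (TiCl3(DME)1.5, Zn(Cu), DME, reflux, slow addition), giving the cyclononene ketal F3; any E isomer is equilibrated to Z with PhSSPh and light. Aqueous HCl in acetone removes the ketal and the route is rejoined at 14.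

Step 3. What may go wrong: low conversion at the β-carbon next to the quaternary centre, or low enantioselectivity. Fallback: it sets out from cyclobutene 5. Vinylmagnesium bromide with catalytic CuI and Me3SiCl, then NaOMe equilibration, gives the racemic trans ester F4. Saponification gives the racemic acid F5, which is resolved by crystallising the salt F6 with 1-phenylethylamine (enantiomer chosen so that the salt of the required acid separates). Acidification liberates the (1R,2S) acid F7, and re-esterification (MeI, K2CO3) rejoins the route at 7.

Further compounds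
F0 | step 14 | none | none
F1 | step 6 | 2-(but-3-en-1-yl)-2-[(1R,2S)-3,3-dimethyl-2-(3-methylbut-3-en-1-yl)cyclobutyl]-1,3-dioxolane | C=CCCC1(OCCO1)[C@@H]2CC(C)(C)[C@H]2CCC(C)=C
F2 | step 6 | 3-{2-[(1R,2S)-3,3-dimethyl-2-(3-oxobutyl)cyclobutyl]-1,3-dioxolan-2-yl}propanal | O=CCCC1(OCCO1)[C@@H]2CC(C)(C)[C@H]2CCC(C)=O
F3 | step 6 | ethylene ketal of 14 (spiro-1,3-dioxolane at C8) | O1CCOC12CC/C=C(C)\CC[C@H]3[C@H]2CC3(C)C
F4 | step 3 | rac-trans methyl 3,3-dimethyl-2-vinylcyclobutane-1-carboxylate | COC(=O)C1CC(C)(C)C1C=C
F5 | step 3 | rac-trans 3,3-dimethyl-2-vinylcyclobutane-1-carboxylic acid | OC(=O)C1CC(C)(C)C1C=C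
F6 | step 3 | 1-phenylethylammonium (1R,2S)-3,3-dimethyl-2-vinylcyclobutane-1-carboxylate (one enantiomer of the amine, drawn without its configuration) | [O-]C(=O)[C@@H]1CC(C)(C)[C@H]1C=C.CC([NH3+])c1ccccc1
F7 | step 3 | (1R,2S)-3,3-dimethyl-2-vinylcyclobutane-1-carboxylic acid | OC(=O)[C@@H]1CC(C)(C)[C@H]1C=C
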